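The runs were generated by integration with constants of no real substance; the scatter is artificial.

A slow flask was my worry: violet, at 80 °C, might stop short for want of time, not for want of G.

all flasks: Q 0.2 mol%

|  | D | G | temperature | remark | time |
|---|---|---|---|---|---|
| autumn | 10 mM | 0.90 equiv | 120 °C | run made earlier |  |
| green | 5.0 mM | 0.900 equiv | 120 °C |  | 15 min |
| blue | 5.0 mM | 0.900 equiv | 100 °C |  | 15 min |
| violet | 5.0 mM | 0.900 equiv | 80 °C |  | 15 min |

- autumn (time / s: X / %, D / %): 10.0: 31, 67; 12.0: 33, 67; 20.0: 49, 58; 30.0: 57, 44; 50.0: 74, 28; 90.0: 83, 15

(scatter of a reading: 2 percentage points)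

1. the best flask by amount of X, in percent of the D charged; "all alike" if 1.5 percentage points covers them all (green / blue / violet / all alike)
2. amount of X at the end, in percent of the D charged, green
3. amount of X at the end, in percent of the D charged, blue
4. amount of X at the end, in percent of the D charged, violet

- the analysis behind the earlier runs scatters by 2 percentage points, standard deviation
- the earlier runs do not show what temperature does; that part of a forecast is a guess
- no earlier run changes the charge of Q; that part of a forecast is a guess

In the autumn run, D and X still summed to 98.0 % at 90.0 s, so I assumed one G per X, with G as the limiting reagent. I called the charge of G, in percent of D, the ceiling c: 90.0 %.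

I then solved two extremes. In the fast one, the catalyst stays saturated, the rate holds steady, and X climbs straight to c and stops. In the slow one, the rate is k·D·G. Let K be k times the starting D, e the excess of D over G as a fraction of D, and d and g the fractions of D and G left, both on the D charged. Integration gives eKt = ln(c·d/g). Near the end d hardly moves, so G dies away pseudo-first-order, with g = c·e·exp(−t/τ) and τ = 1/(eK).

The autumn run lay between the two. X gained 57 % in the first 30.0 s but 9 percentage points in the last 40.0 s, so the rate was not steady. K, read from the readings, rose from 0.0531 /s to 0.0869 /s, so the tail looked shorter than k·D·G implies.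

Taking the lower K and halving it for green's dilution, I got τ = 6.28 min. That left green 0.82 points short of c at 15 min, inside the scatter. A flask slowed by a factor 2 would be 2.7 points short. No run showed the slowing with temperature, so my own commitment was c for green and, as a guess from that twice-slowed flask, 87.3 % for blue and violet.

The forecast, lower than my ceiling for blue, gave 89 %, 84 % and 65 % for green, blue and violet, with green best: “Temperature is a guess”.

The flasks gave green 90.0 %, blue 90.0 % and violet 90.0 %, so the answer was all alike.

    D + Q → J (k = 4800 /M/s, Ea = 29.0 kJ/mol)
    J → Z (k = 16.0 /s, Ea = 80.0 kJ/mol)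
    G + Z ⇌ L (K = 620 /M, k = 15000 /M/s, Ea = 24.0 kJ/mol, ΔH = 13.0 kJ/mol)
    L → E (k = 5.70 /s, Ea = 69.0 kJ/mol)
    E ⇌ Q + X (K = 0.00190 M, k = 12.0 /s, Ea = 89.0 kJ/mol, ΔH = −34.0 kJ/mol)
    (constants at 80 °C)

Violet stopped at the ceiling 90.0 % because G ran short. By 7.50 min it held 0.529 % of its G, and with that shortage taken away the same flask reached 99.9 %. For the neighbour of green with 0.540 equiv of G, c is 54.0 %, and that flask gave 54.0 %.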